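**Retrosynthetic overview**
1. Forward plan: lutein 1 → dienol 2 → enone 3 → epoxide 4 → target 5; three steps, no C–C bond is made.
2. Key disconnection (C3'–O): 5 ⇐ 4, where the oxirane C4'–O bond is pushed open from the enone γ-carbon C6 through eleven conjugated C=C bonds, giving retro-polyene, dienone and free 3'-OH together.
3. 4 ⇐ 3: catalyst-controlled manganese–salen oxygen transfer to the only cis-disubstituted, chain-terminal C3'=C4' bond; this C–O bond formation sets the single stereocentre.
4. 3 ⇐ 2 ⇐ 1: Oppenauer oxidation with conjugative double-bond shift; acid dehydration of the allylic carbinol of lutein.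
5. Rings: both carbocycles are bought with lutein; the only ring formed is the transient oxirane of 4 (step 3).

Assumption: crystalline marigold (3R,3'R,6'R)-lutein counts as cheap and commercial; locants follow lutein throughout (unprimed = half ending in the ring that becomes the keto ring of 5, primed = half ending in the ring that becomes the hydroxy ring).

Step 1
Reactants: 1 (3R,3'R,6'R)-lutein
Product: 2 (3R)-3',4'-didehydro-β,β-caroten-3-ol
Conditions: H2SO4 (aq, cat.), 1-propanol/H2O, 90 °C, N2, dark; crystallise
Reagents that add atoms: none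
Why: Acid-catalysed E1 dehydration of the allylic ε-ring carbinol (allyl cation C3'–C5', loss of H-6'), in which reversible protonation funnels regioisomeric dienes to the fully conjugated 3',4'-didehydro-β ring while the non-allylic (3R)-carbinol does not ionise.

Step 2
Reactants: 2 (3R)-3',4'-didehydro-β,β-caroten-3-ol
Product: 3 (6RS)-3',4'-didehydro-ε,β-caroten-3-one
Conditions: Al(OiPr)3 (30 mol %), cyclohexanone (10 equiv), toluene, 90 °C, N2, dark
Reagents that add atoms: none
Why: Oppenauer oxidation (hydride transfer from the aluminium alkoxide of 2 to cyclohexanone) with conjugation of the first-formed β,γ-enone as in cholesterol → cholest-4-en-3-one; C6 forms as a racemic centre that step 3 erases, and the C3 carbinol centre of lutein is spent here because the target's only stereocentre is made in step 3.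

Step 3
Reactants: 3 (6RS)-3',4'-didehydro-ε,β-caroten-3-one
Product: 5 (3'S,6E,6'E)-3'-hydroxy-4',5'-didehydro-4,5'-retro-β,β-caroten-3-one (eschscholtzxanthone; target), via (3'S,4'R)-3',4'-epoxide 4 (not isolated)
Conditions: (R,R)-[N,N'-bis(3,5-di-tert-butylsalicylidene)cyclohexane-1,2-diaminato]MnCl (5 mol %), NMO (5 equiv), mCPBA (1.0 equiv), CH2Cl2, −78 °C; then DBU (3 equiv), −78 → 0 °C; then heptane, 80 °C, crystallise (6E,6'E)
Reagents that add atoms: mCPBA (3-chloroperoxybenzoic acid), OOC(=O)c1cccc(Cl)c1
Why: Proposed new method: a site- and enantioselective Jacobsen–Katsuki oxygen transfer to a carotenoid, followed in the same flask by a 1,24-epoxide-opening relay; the manganese oxo species (pentavalent manganese) takes cis-disubstituted conjugated alkenes by side-on approach, and C3'=C4' of 3 is the only such alkene and the electron-rich terminus of the undecaene (every other C=C is trans-disubstituted, E-trisubstituted, tetrasubstituted or part of the electron-poor enone), so the new C–O bonds go to C3'/C4'; by analogy with indene, where the (R,R)-catalyst gives the (1R,2S)-oxide (benzylic carbon ↔ C4', homobenzylic carbon ↔ C3'), the (3'S,4'R)-epoxide 4 is expected and this sets C3'; DBU then removes the γ-hydrogen at C6 of the enone and the extended enolate pushes the C4'–O bond open through eleven conjugated C=C bonds (E1cB), leaving the C3'–O bond untouched (3'S retained) and giving dienone, retro-polyene and alcohol at once; closest known reactions are the (salen)Mn epoxidation of cis-alkenes in indene, chromenes and conjugated cyclic dienes, the base isomerisation of γ,δ-epoxy enones to γ-hydroxy dienones, and the acid-induced 1,22-elimination of 4-hydroxy carotenoids to retro-dehydro carotenoids.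

**Compound list**
1 | (3R,3'R,6'R)-β,ε-carotene-3,3'-diol (lutein) | CC1=C(/C=C/C(C)=C/C=C/C(C)=C/C=C/C=C(C)/C=C/C=C(C)/C=C/[C@H]2C(C)=C[C@H](O)CC2(C)C)C(C)(C)C[C@H](O)C1 | starting material
2 | (3R)-3',4'-didehydro-β,β-caroten-3-ol (all-E; 3-hydroxy-β ring at one end, 6,6-dimethyl-2-methylcyclohexa-1,3-diene ring conjugated to the chain at the other) | CC1=C(/C=C/C(C)=C/C=C/C(C)=C/C=C/C=C(C)/C=C/C=C(C)/C=C/C2=C(C)C=CCC2(C)C)C(C)(C)C[C@H](O)C1 | intermediate
3 | (6RS)-3',4'-didehydro-ε,β-caroten-3-one (3-oxo-ε ring: C3=O, C4=C5, H on C6; 3',4'-didehydro-β ring at the other end; by end-group citation order: 3,4-didehydro-β,ε-caroten-3'-one) | CC1=CC(=O)CC(C)(C)C1/C=C/C(C)=C/C=C/C(C)=C/C=C/C=C(C)/C=C/C=C(C)/C=C/C2=C(C)C=CCC2(C)C | intermediate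
4 | (3'S,4'R,6RS)-3',4'-epoxy-ε,β-caroten-3-one (cis-fused oxirane on the former C3'=C4' bond of 3) | CC1=CC(=O)CC(C)(C)C1/C=C/C(C)=C/C=C/C(C)=C/C=C/C=C(C)/C=C/C=C(C)/C=C/C2=C(C)[C@H]3O[C@H]3CC2(C)C | intermediate
5 | (3'S,6E,6'E)-3'-hydroxy-4',5'-didehydro-4,5'-retro-β,β-caroten-3-one (eschscholtzxanthone, CNP0279160.1) | CC1=CC(=O)CC(C)(C)\C1=C/C=C(C)/C=C/C=C(C)/C=C/C=C/C(C)=C/C=C/C(C)=C/C=C1/C(C)=C[C@@H](O)CC1(C)C | target

**Totals**
Total step count: 3. Longest linear sequence: 3.

**Steps most likely to fail**

Step 3 (the proposed new step) is the most likely to fail. The risks are: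
- oxidation at other sites or bleaching of the polyene through its radical cation;
- modest ee, or the opposite sense of induction, which would be answered within the step by the (S,S)-catalyst;
- racemisation of 5 if the base is too strong, since the C3' hydrogen is vinylogously acidic; this is why DBU is used and not an alkoxide;
- a mixture of 6/6' E/Z isomers. These equilibrate on heating; the (6E,6'E) isomer is collected by crystallisation and the mother liquor re-equilibrated.

The fallback uses known chemistry, sets out from 1 and returns at 5. It keeps the carbinol of the β ring of lutein as the stereocentre, so the roles of the two rings are exchanged. MnO2 (CH2Cl2, room temperature) oxidises only the allylic ε-ring carbinol of lutein to (3R,6'R)-3-hydroxy-β,ε-caroten-3'-one F4. N-Bromosuccinimide (CHCl3, −20 °C) brominates the allylic C4 to (3S,4RS,6'R)-4-bromo-3-hydroxy-β,ε-caroten-3'-one F5, which is not isolated (3S only through the priority change; the carbinol is untouched). N-Ethylmorpholine (60 °C) then removes HBr across the polyene (Br from C4, H from C6'). This is the dehydrogenation known for zeaxanthin → eschscholtzxanthin and β-carotene → retro-dehydro-β-carotene. The (3R) centre of lutein is carried over unchanged and reads (3'S) in 5 because C4' outranks C2' once it is sp2. The historically low yield and over-bromination of this dehydrogenation are why it is only the fallback.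

Step 2 is the next most likely to fail. The aluminium alkoxide at 90 °C may carry the conjugation further (proton delivered to C3', which removes the C3'=C4' bond needed in step 3) or give aldol by-products with cyclohexanone. The fallback sets out from 2 and returns at 3. Dess–Martin periodinane (NaHCO3, CH2Cl2, 0 °C) gives the unconjugated ketone 3',4'-didehydro-β,β-caroten-3-one F3 under non-equilibrating conditions. A catalytic amount of DBU (CH2Cl2, 0 °C, short contact) then moves the ring double bond into conjugation by kinetic γ-protonation next to the carbonyl, giving 3.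

Step 1 is the third risk. Hot acid may leave regioisomeric dienes (exocyclic-methylene and 2',3'-ene isomers) and cause E/Z scrambling. The fallback sets out from 1 and returns at 2. Lutein is peracetylated (Ac2O, pyridine) to (3R,3'R,6'R)-lutein diacetate F1. Pd(PPh3)4 (zerovalent palladium, 5 mol %, Et3N, THF, 60 °C) ionises only the allylic acetate, and Tsuji–Trost-type 1,4-elimination through the π-allyl complex with loss of H-6' gives (3R)-3',4'-didehydro-β,β-caroten-3-yl acetate F2. K2CO3 in MeOH/THF then frees 2.

**Further compounds**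
F1 | step 1 | (3R,3'R,6'R)-lutein diacetate | CC1=C(/C=C/C(C)=C/C=C/C(C)=C/C=C/C=C(C)/C=C/C=C(C)/C=C/[C@H]2C(C)=C[C@H](OC(C)=O)CC2(C)C)C(C)(C)C[C@H](OC(C)=O)C1
F2 | step 1 | (3R)-3',4'-didehydro-β,β-caroten-3-yl acetate | CC1=C(/C=C/C(C)=C/C=C/C(C)=C/C=C/C=C(C)/C=C/C=C(C)/C=C/C2=C(C)C=CCC2(C)C)C(C)(C)C[C@H](OC(C)=O)C1
F3 | step 2 | 3',4'-didehydro-β,β-caroten-3-one | CC1=C(/C=C/C(C)=C/C=C/C(C)=C/C=C/C=C(C)/C=C/C=C(C)/C=C/C2=C(C)C=CCC2(C)C)C(C)(C)CC(=O)C1
F4 | step 3 | (3R,6'R)-3-hydroxy-β,ε-caroten-3'-one | CC1=C(/C=C/C(C)=C/C=C/C(C)=C/C=C/C=C(C)/C=C/C=C(C)/C=C/[C@H]2C(C)=CC(=O)CC2(C)C)C(C)(C)C[C@H](O)C1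
F5 | step 3 | (3S,4RS,6'R)-4-bromo-3-hydroxy-β,ε-caroten-3'-one | CC1=C(/C=C/C(C)=C/C=C/C(C)=C/C=C/C=C(C)/C=C/C=C(C)/C=C/[C@H]2C(C)=CC(=O)CC2(C)C)C(C)(C)C[C@H](O)C1Br
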